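**Strategy.** Numbering: guaiacyl ring–C7H2–C8H(C9H2OAc)–C8′H(C9′H3)–C7′H2–syringyl ring. C8′ carries one methyl group (C9′) and one arylmethyl arm (C7′ to the syringyl ring). This is the imprint of methyl and a metal adding across a C8′=C7′ vinyl group on C8. The C8′–C9′ and C7′–aryl bonds are cut together. In one flask Me3Al adds to the vinyl group under a chiral zirconocene, setting C8′, and the primary C7′–metal bond is coupled with the protected syringyl bromide. The precursor is an enantiopure 1-alkene whose C8 (S) bears the O-benzylated guaiacylmethyl arm, a CH2OTBS arm and the vinyl group. It is made by auxiliary-controlled deconjugative alkylation.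

Key step: step 7

Assumption: the face rule known for simple 1-alkenes (the (−)-zirconocene leads to (R)-2-methylalkan-1-ols) is taken to hold for the allylic-branched alkene. This points to the (+)-antipode, and both antipodes should be compared on a small scale first.

Step 1
Reactants: 1 [4-(benzyloxy)-3-methoxyphenyl]methanol (O-benzylvanillyl alcohol, commercial)
Product: 2 1-(benzyloxy)-4-(bromomethyl)-2-methoxybenzene (O-benzylvanillyl bromide)
Conditions: PBr3 (0.4 equiv), Et2O, 0 °C; used without chromatography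
Reagents that add atoms: phosphorus tribromide, BrP(Br)Br
Why: Bromination of a primary benzylic alcohol through its phosphite ester (SN2 displacement by bromide) is fast at 0 °C on this electron-rich ring and leaves the aryl ethers untouched.

Step 2
Reactants: 3 (4S)-4-benzyl-1,3-oxazolidin-2-one; 4 (E)-but-2-enoic anhydride (crotonic anhydride)
Product: 5 (4S)-4-benzyl-3-[(2E)-but-2-enoyl]-1,3-oxazolidin-2-one
Conditions: LiCl, Et3N, THF, 0 to 23 °C
Reagents that add atoms: none
Why: LiCl-promoted N-acylation of an oxazolidinone with an anhydride under a mild amine base gives the enoyl imide without touching the C4 stereocentre of the auxiliary.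

Step 3
Reactants: 5 (4S)-4-benzyl-3-[(2E)-but-2-enoyl]-1,3-oxazolidin-2-one; 2 O-benzylvanillyl bromide
Product: 7 (4S)-4-benzyl-3-{(2S)-2-[4-(benzyloxy)-3-methoxybenzyl]but-3-enoyl}-1,3-oxazolidin-2-one, via sodium dienolate 6 (not isolated)
Conditions: NaN(SiMe3)2 (1.1 equiv), THF, −78 °C; then 2 (1.5 equiv), −78 to −40 °C; AcOH quench at −78 °C
Reagents that add atoms: none
Why: Evans asymmetric alkylation in its deconjugative form: NaN(SiMe3)2 removes a γ-hydrogen of 5 to give the sodium-chelated Z-dienolate 6, which the reactive benzylic bromide alkylates at Cα rather than Cγ on the face opposite the C4 benzyl group, so C8 is set as S and the double bond ends up as the terminal vinyl group.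

Step 4
Reactants: 7 alkylated imide
Product: 8 (2S)-2-[4-(benzyloxy)-3-methoxybenzyl]but-3-en-1-ol
Conditions: LiBH4, MeOH (1 equiv each relative to hydride source), Et2O, 0 °C
Reagents that add atoms: none
Why: Reductive cleavage of an N-acyl oxazolidinone: the borohydride attacks the exocyclic carbonyl, the cold and barely basic medium should leave C8 and the unconjugated vinyl group untouched, and the auxiliary 3 is recovered.

Step 5
Reactants: 8 (2S)-2-[4-(benzyloxy)-3-methoxybenzyl]but-3-en-1-ol
Product: 9 tert-butyl({(2S)-2-[4-(benzyloxy)-3-methoxybenzyl]but-3-en-1-yl}oxy)dimethylsilane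
Conditions: TBSCl, imidazole, CH2Cl2, 23 °C
Reagents that add atoms: tert-butyldimethylsilyl chloride, CC(C)(C)[Si](C)(C)Cl
Why: Imidazole-mediated silylation of an unhindered primary alcohol removes the only acidic hydrogen and shields O9 from aluminium and zirconium.

Step 6
Reactants: 10 4-bromo-2,6-dimethoxyphenol
Product: 11 2-(benzyloxy)-5-bromo-1,3-dimethoxybenzene
Conditions: BnBr, K2CO3, DMF, 50 °C
Reagents that add atoms: benzyl bromide, BrCc1ccccc1
Why: Williamson ether synthesis on the phenoxide masks the acidic phenol with the same group used on the guaiacyl ring, so both fall together at the end.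

Step 7
Reactants: 9 silyl ether of the (2S)-butenol; 12 trimethylaluminium; 11 2-(benzyloxy)-5-bromo-1,3-dimethoxybenzene
Product: 15 tert-butyldimethylsilyl ether of (2S,3R)-2-[4-(benzyloxy)-3-methoxybenzyl]-4-[4-(benzyloxy)-3,5-dimethoxyphenyl]-3-methylbutan-1-ol, via alkyldimethylalane 13 (not isolated), via alkylzinc triflate 14 (not isolated)
Conditions: Me3Al (3 equiv), (+)-bis(1-neomenthylindenyl)zirconium dichloride (5–10 mol %), methylaluminoxane (MeAlO)n (0.5 equiv), CH2Cl2, 0 to 23 °C; evaporate CH2Cl2 and excess Me3Al in vacuo; Zn(OTf)2 (1.1 equiv), DMF, 70 °C; then 11 (3 equiv), Pd(P(t-Bu)3)2 (5 mol %), DMF, 23 to 50 °C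
Reagents that add atoms: trimethylaluminium (12), C[Al](C)C
Why: Me3Al and the zirconocene dichloride form a cationic methylzirconocene (tetravalent zirconium) that inserts the vinyl group of 9 with methyl going to C8′ and zirconium to C7′, and alkyl exchange with aluminium releases alane 13 before β-hydride elimination can occur. After the excess Me3Al has been pumped off, Zn(OTf)2 in DMF passes the C7′ alkyl group to zinc (14), which transmetalates to the aryl–palladium bromide (divalent palladium) formed from 11 and Pd(P(t-Bu)3)2 (zerovalent palladium), and reductive elimination forms the C7′–aryl bond. The closest known reaction type is the zirconium-catalysed asymmetric carboalumination of 1-alkenes run in one flask with a zinc-relayed Negishi coupling, whose scope covers silyl-protected alkenols and, more slowly, alkenes branched at the allylic carbon (hence the aluminoxane accelerator); no ring is closed. C8′ is the only new stereocentre and is controlled by the chiral zirconocene: C8 takes the place of the alkyl chain and C7′ that of the carbinol carbon in the rule for simple 1-alkenes, so the (+)-antipode should give 8′R, with the resident C8 centre acting only as a matched or mismatched modifier. Regiochemistry is inherent to the insertion, and chemoselectivity is secured by a substrate with one monosubstituted alkene, no acidic hydrogen, a bulky silyl ether that keeps O9 off the metals, and inert aryl ethers. The two methyl groups left on aluminium can compete for palladium, so the cheap bromide 11 is used in excess, and any C8′ epimer is a diastereomer that can be removed by chromatography at 15 or 16.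

Step 8
Reactants: 15 silyl ether from the key step
Product: 16 (2S,3R)-2-[4-(benzyloxy)-3-methoxybenzyl]-4-[4-(benzyloxy)-3,5-dimethoxyphenyl]-3-methylbutan-1-ol
Conditions: Bu4NF, THF, 23 °C
Reagents that add atoms: none
Why: Fluoride-induced desilylation is driven by the strong Si–F bond and affects neither the benzyl ethers nor the two non-epimerisable stereocentres.

Step 9
Reactants: 16 primary alcohol
Product: 17 (2S,3R)-2-[4-(benzyloxy)-3-methoxybenzyl]-4-[4-(benzyloxy)-3,5-dimethoxyphenyl]-3-methylbutyl acetate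
Conditions: Ac2O, pyridine, DMAP (cat.), CH2Cl2, 23 °C
Reagents that add atoms: acetic anhydride, CC(=O)OC(C)=O
Why: DMAP-catalysed acetylation meets only one free hydroxyl group because both phenols are still benzylated, so the acetate can go nowhere but O9.

Step 10
Reactants: 17 dibenzyl acetate
Product: 18 (2S,3R)-2-(4-hydroxy-3-methoxybenzyl)-4-(4-hydroxy-3,5-dimethoxyphenyl)-3-methylbutyl acetate (target)
Conditions: H2 (1 atm), 10% Pd/C, EtOAc, 23 °C
Reagents that add atoms: none
Why: Catalytic hydrogenolysis cleaves both aryl benzyl ethers under neutral conditions, while the non-benzylic primary acetate, the methoxy groups and both stereocentres are inert and the aprotic solvent avoids acetyl transfer.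

**Compound list**
1 | [4-(benzyloxy)-3-methoxyphenyl]methanol | COc1cc(CO)ccc1OCc1ccccc1 | starting material
2 | 1-(benzyloxy)-4-(bromomethyl)-2-methoxybenzene | COc1cc(CBr)ccc1OCc1ccccc1 | intermediate
3 | (4S)-4-benzyl-1,3-oxazolidin-2-one | O=C1N[C@@H](Cc2ccccc2)CO1 | starting material
4 | (E)-but-2-enoic anhydride | C/C=C/C(=O)OC(=O)/C=C/C | starting material
5 | (4S)-4-benzyl-3-[(2E)-but-2-enoyl]-1,3-oxazolidin-2-one | C/C=C/C(=O)N1[C@@H](Cc2ccccc2)COC1=O | intermediate
6 | sodium (1Z)-1-[(4S)-4-benzyl-2-oxo-1,3-oxazolidin-3-yl]buta-1,3-dien-1-olate | [Na+].C=C/C=C(\[O-])N1[C@@H](Cc2ccccc2)COC1=O | intermediate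
7 | (4S)-4-benzyl-3-{(2S)-2-[4-(benzyloxy)-3-methoxybenzyl]but-3-enoyl}-1,3-oxazolidin-2-one | COc1cc(C[C@H](C(=O)N2[C@@H](Cc3ccccc3)COC2=O)C=C)ccc1OCc1ccccc1 | intermediate
8 | (2S)-2-[4-(benzyloxy)-3-methoxybenzyl]but-3-en-1-ol | COc1cc(C[C@H](CO)C=C)ccc1OCc1ccccc1 | intermediate
9 | tert-butyl({(2S)-2-[4-(benzyloxy)-3-methoxybenzyl]but-3-en-1-yl}oxy)dimethylsilane | COc1cc(C[C@H](CO[Si](C)(C)C(C)(C)C)C=C)ccc1OCc1ccccc1 | intermediate
10 | 4-bromo-2,6-dimethoxyphenol | COc1cc(Br)cc(OC)c1O | starting material
11 | 2-(benzyloxy)-5-bromo-1,3-dimethoxybenzene | COc1cc(Br)cc(OC)c1OCc1ccccc1 | intermediate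
12 | trimethylaluminium | C[Al](C)C | starting material
13 | {(2S,3S)-3-[4-(benzyloxy)-3-methoxybenzyl]-4-[(tert-butyldimethylsilyl)oxy]-2-methylbutyl}dimethylaluminium (same spatial arrangement at C8′ as in 15; the descriptor changes because CH2Al outranks C8) | COc1cc(C[C@H](CO[Si](C)(C)C(C)(C)C)[C@H](C)C[Al](C)C)ccc1OCc1ccccc1 | intermediate
14 | {(2S,3S)-3-[4-(benzyloxy)-3-methoxybenzyl]-4-[(tert-butyldimethylsilyl)oxy]-2-methylbutyl}zinc trifluoromethanesulfonate | COc1cc(C[C@H](CO[Si](C)(C)C(C)(C)C)[C@H](C)C[Zn]OS(=O)(=O)C(F)(F)F)ccc1OCc1ccccc1 | intermediate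
15 | tert-butyldimethylsilyl ether of (2S,3R)-2-[4-(benzyloxy)-3-methoxybenzyl]-4-[4-(benzyloxy)-3,5-dimethoxyphenyl]-3-methylbutan-1-ol | COc1cc(C[C@H](CO[Si](C)(C)C(C)(C)C)[C@H](C)Cc2cc(OC)c(OCc3ccccc3)c(OC)c2)ccc1OCc1ccccc1 | intermediate
16 | (2S,3R)-2-[4-(benzyloxy)-3-methoxybenzyl]-4-[4-(benzyloxy)-3,5-dimethoxyphenyl]-3-methylbutan-1-ol | COc1cc(C[C@H](CO)[C@H](C)Cc2cc(OC)c(OCc3ccccc3)c(OC)c2)ccc1OCc1ccccc1 | intermediate
17 | (2S,3R)-2-[4-(benzyloxy)-3-methoxybenzyl]-4-[4-(benzyloxy)-3,5-dimethoxyphenyl]-3-methylbutyl acetate | COc1cc(C[C@H](COC(C)=O)[C@H](C)Cc2cc(OC)c(OCc3ccccc3)c(OC)c2)ccc1OCc1ccccc1 | intermediate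
18 | (2S,3R)-2-(4-hydroxy-3-methoxybenzyl)-4-(4-hydroxy-3,5-dimethoxyphenyl)-3-methylbutyl acetate | COc1cc(C[C@H](COC(C)=O)[C@H](C)Cc2cc(OC)c(O)c(OC)c2)ccc1O | target

**Total step count:** 10. **Longest linear sequence:** 8 (steps 1, 3, 4, 5, 7, 8, 9, 10, from compound 1).

**Steps most likely to fail**

**Step 7.**
- Risk: insertion into the allylic-branched vinyl group may be slow. Face selection may be eroded if the catalyst and the C8 centre are mismatched. In the coupling half, methyl transfer from aluminium or β-hydride elimination from the alkyl–palladium species may outrun the desired transfer.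
- Fallback: it sets out from 2 and 3 and comes back at 16. The two stereocentres are made in the reverse order, so no branched alkene has to be carbometalated.
- Commercial 4-allyl-2,6-dimethoxyphenol is benzylated (BnBr, K2CO3, DMF) to 5-allyl-2-(benzyloxy)-1,3-dimethoxybenzene F1.
- This unbranched allylarene is a well-documented substrate class. It is methylaluminated with Me3Al and (−)-bis(1-neomenthylindenyl)zirconium dichloride in CH2Cl2, then quenched with I2 in THF, to give 2-(benzyloxy)-5-[(2R)-3-iodo-2-methylpropyl]-1,3-dimethoxybenzene F2.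
- Iodine–lithium exchange (t-BuLi, Et2O, −78 °C) and carboxylation with CO2 give (3R)-4-[4-(benzyloxy)-3,5-dimethoxyphenyl]-3-methylbutanoic acid F3.
- Coupling to 3 (pivaloyl chloride, Et3N, LiCl, THF) gives (4S)-4-benzyl-3-{(3R)-4-[4-(benzyloxy)-3,5-dimethoxyphenyl]-3-methylbutanoyl}-1,3-oxazolidin-2-one F4. At this stage the minor C8′ isomer has become a diastereomer and can be removed by crystallisation or chromatography.
- Evans alkylation (NaN(SiMe3)2, THF, −78 °C, then 2) sets C8 as S under auxiliary control and gives (4S)-4-benzyl-3-{(2S,3R)-2-[4-(benzyloxy)-3-methoxybenzyl]-4-[4-(benzyloxy)-3,5-dimethoxyphenyl]-3-methylbutanoyl}-1,3-oxazolidin-2-one F5.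
- LiBH4/MeOH reduction then delivers alcohol 16.

**Step 3.**
- Risk: proton exchange between product and dienolate may move the double bond into conjugation or erode the configuration at C8. Attack at the γ-carbon or conjugate addition of the amide base to 5 may also compete.
- Fallback: it sets out from 2 and comes back at 9. C8 is set by enzymatic desymmetrisation instead of enolate chemistry.
- Diethyl malonate is alkylated with 2 (NaH, THF) to diethyl 2-[4-(benzyloxy)-3-methoxybenzyl]malonate F6.
- LiAlH4 in THF gives 2-[4-(benzyloxy)-3-methoxybenzyl]propane-1,3-diol F7.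
- Lipase-catalysed monoacetylation with vinyl acetate gives (2R)-2-[4-(benzyloxy)-3-methoxybenzyl]-3-hydroxypropyl acetate F8. Burkholderia cepacia or porcine pancreatic lipase is picked by screening for the R product.
- TBSCl and imidazole give (2S)-2-[4-(benzyloxy)-3-methoxybenzyl]-3-[(tert-butyldimethylsilyl)oxy]propyl acetate F9.
- K2CO3 in MeOH at 0 °C, kept cold to suppress silyl migration, gives (2S)-2-[4-(benzyloxy)-3-methoxybenzyl]-3-[(tert-butyldimethylsilyl)oxy]propan-1-ol F10.
- Dess–Martin periodinane buffered with NaHCO3 gives (2R)-2-[4-(benzyloxy)-3-methoxybenzyl]-3-[(tert-butyldimethylsilyl)oxy]propanal F11.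
- F11 is methylenated at once by a Wittig reaction (Ph3P=CH2, THF, −78 to 0 °C) to 9.

**Step 4.**
- Risk: hydride may attack the ring carbonyl of the hindered imide, opening the auxiliary. Base-induced migration of the vinyl double bond during a slow reduction is the other concern.
- Fallback: it sets out from 7 and comes back at 8. The auxiliary is first removed by hydroperoxide, which selects the exocyclic carbonyl (LiOH, H2O2, THF/H2O, 0 °C), giving (2S)-2-[4-(benzyloxy)-3-methoxybenzyl]but-3-enoic acid F12.
- The acid is then reduced with LiAlH4 in Et2O at 0 °C to 8.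

**Further compounds**
F1 | step 7 | 5-allyl-2-(benzyloxy)-1,3-dimethoxybenzene | C=CCc1cc(OC)c(OCc2ccccc2)c(OC)c1
F2 | step 7 | 2-(benzyloxy)-5-[(2R)-3-iodo-2-methylpropyl]-1,3-dimethoxybenzene | IC[C@H](C)Cc1cc(OC)c(OCc2ccccc2)c(OC)c1
F3 | step 7 | (3R)-4-[4-(benzyloxy)-3,5-dimethoxyphenyl]-3-methylbutanoic acid | OC(=O)C[C@H](C)Cc1cc(OC)c(OCc2ccccc2)c(OC)c1
F4 | step 7 | (4S)-4-benzyl-3-{(3R)-4-[4-(benzyloxy)-3,5-dimethoxyphenyl]-3-methylbutanoyl}-1,3-oxazolidin-2-one | O=C(C[C@H](C)Cc1cc(OC)c(OCc2ccccc2)c(OC)c1)N1[C@@H](Cc2ccccc2)COC1=O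
F5 | step 7 | (4S)-4-benzyl-3-{(2S,3R)-2-[4-(benzyloxy)-3-methoxybenzyl]-4-[4-(benzyloxy)-3,5-dimethoxyphenyl]-3-methylbutanoyl}-1,3-oxazolidin-2-one | COc1cc(C[C@H](C(=O)N2[C@@H](Cc3ccccc3)COC2=O)[C@H](C)Cc2cc(OC)c(OCc3ccccc3)c(OC)c2)ccc1OCc1ccccc1
F6 | step 3 | diethyl 2-[4-(benzyloxy)-3-methoxybenzyl]malonate | CCOC(=O)C(Cc1ccc(OCc2ccccc2)c(OC)c1)C(=O)OCC
F7 | step 3 | 2-[4-(benzyloxy)-3-methoxybenzyl]propane-1,3-diol | COc1cc(CC(CO)CO)ccc1OCc1ccccc1
F8 | step 3 | (2R)-2-[4-(benzyloxy)-3-methoxybenzyl]-3-hydroxypropyl acetate | COc1cc(C[C@H](CO)COC(C)=O)ccc1OCc1ccccc1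
F9 | step 3 | (2S)-2-[4-(benzyloxy)-3-methoxybenzyl]-3-[(tert-butyldimethylsilyl)oxy]propyl acetate | COc1cc(C[C@H](CO[Si](C)(C)C(C)(C)C)COC(C)=O)ccc1OCc1ccccc1
F10 | step 3 | (2S)-2-[4-(benzyloxy)-3-methoxybenzyl]-3-[(tert-butyldimethylsilyl)oxy]propan-1-ol | COc1cc(C[C@H](CO[Si](C)(C)C(C)(C)C)CO)ccc1OCc1ccccc1
F11 | step 3 | (2R)-2-[4-(benzyloxy)-3-methoxybenzyl]-3-[(tert-butyldimethylsilyl)oxy]propanal | COc1cc(C[C@H](CO[Si](C)(C)C(C)(C)C)C=O)ccc1OCc1ccccc1
F12 | step 4 | (2S)-2-[4-(benzyloxy)-3-methoxybenzyl]but-3-enoic acid | COc1cc(C[C@H](C(=O)O)C=C)ccc1OCc1ccccc1
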